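**Plan**

1. Locants: decalin C1–C10 (C4 = CMe2, C5 = ring-fusion CH, C8 = CHMe, C9 = quaternary C, alkene C1=C10; ring A = C1–C5/C10, ring B = C5–C10); linker C11–C12; peroxide ring O1'–O2'–C3'–C4'–C5'–C6' (C6' carries CH3 and C12); Cα = the CH(CH3)CO2H carbon on C3'.
2. Retrosynthetic cuts: O2'–C3' (hydroperoxide SN2 on a mesylate) and C6'–O1' (perhydrolysis of a C5'–C6' epoxide) of the 1,2-dioxane; then C4'–C5' (alkenylalanate + Roche-ester epoxide); then C7–C8 and C9–C10 of ring B in one operation.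
3. Enabling feature: ring B holds the C8(H)Me–C9(quaternary) pair between C7H2 and the alkene carbon C10, so it is the [4+2] adduct of a ring-A 1-vinylcyclohexene (C10=C5–C6=C7) and an (E)-2-alkylbut-2-enal (C8=C9). The CHO on C9 is the latent C9 methyl; an OTBS group at C1 is the relay that later puts the alkene at C1=C10 and delivers H to C5.
4. Forward order: ring-A diene + enal → ring B by Diels–Alder → CHO to CH3, C1 ketone, conjugation, CBS reduction, reductive allylic transposition → carboalumination/epoxide opening attaches the side chain → directed epoxidation, mesylation, perhydrolysis/ring closure to the 1,2-dioxane, dehydration, diimide, desilylation, oxidation.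
5. Stereochemistry: C8/C9 from enal geometry (relative) and the chiral oxazaborolidinium catalyst (absolute); C5 from the CBS-set C1 carbinol by suprafacial diazene rearrangement; Cα/C3' from the Roche ester and a hydrolytic kinetic resolution (C3' inverted on ring closure); C6' from the (E)-alkene by OH-directed epoxidation and invertive perhydrolysis.

Key step: step 7

Abbreviation: "Dec" = the (1R,2R,4aS)-1,2,5,5-tetramethyl-1,2,3,4,4a,5,6,7-octahydronaphthalen-1-yl group.

Assumption: the (S)-oxazaborolidinium catalyst is taken to leave the C2-Re face of the 2-substituted enal open, as its formyl C–H···O binding model predicts for 2-methylacrolein; the (R)-catalyst would be used if the sense were the opposite.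

**Step 1**
Reactants: 1 4,4-dimethylcyclohexane-1,3-dione
Product: 2 3-ethoxy-6,6-dimethylcyclohex-2-en-1-one
Conditions: EtOH, TsOH (cat.), benzene, reflux (Dean–Stark)
Reagents that add atoms: ethanol CCO
Why: acid-catalysed vinylogous ester formation should occur at the less hindered carbonyl, leaving the C=O beside the gem-dimethyl carbon.

**Step 2**
Reactants: 2 3-ethoxy-6,6-dimethylcyclohex-2-en-1-one
Product: 4 4,4-dimethyl-3-vinylcyclohex-2-en-1-one, via tertiary alcohol 3 (not isolated)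
Conditions: CH2=CHMgBr, THF, 0 °C; then 1 M HCl, 23 °C
Reagents that add atoms: vinylmagnesium bromide C=C[Mg]Br
Why: Stork–Danheiser transposition, in which 1,2-addition to the vinylogous ester carbonyl and acid hydrolysis–dehydration place the vinyl group beside the gem-dimethyl carbon and the carbonyl at the future C1.

**Step 3**
Reactants: 4 4,4-dimethyl-3-vinylcyclohex-2-en-1-one
Product: 5 rac-4,4-dimethyl-3-vinylcyclohex-2-en-1-ol
Conditions: NaBH4, CeCl3·7H2O, MeOH, 0 °C
Reagents that add atoms: none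
Why: Luche reduction gives clean 1,2-reduction of the dienone; the racemic carbinol suffices because this centre becomes trigonal in step 10.

**Step 4**
Reactants: 5 rac-4,4-dimethyl-3-vinylcyclohex-2-en-1-ol
Product: 6 rac-tert-butyl[(4,4-dimethyl-3-vinylcyclohex-2-en-1-yl)oxy]dimethylsilane
Conditions: TBSCl, imidazole, DMF, 23 °C
Reagents that add atoms: tert-butyldimethylsilyl chloride CC(C)(C)[Si](C)(C)Cl
Why: standard silylation masks the C1 oxygen for the Lewis-acid step.

**Step 5**
Reactants: 7 (E)-but-2-enal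
Product: 9 (Z)-2-bromobut-2-enal, via dibromide 8 (not isolated)
Conditions: Br2, CH2Cl2, 0 °C; then Et3N, 0 → 23 °C
Reagents that add atoms: bromine BrBr
Why: bromination–dehydrobromination of an enal gives the α-bromo enal as the isomer with CHO trans to CH3.

**Step 6**
Reactants: 10 (4-bromobut-1-yn-1-yl)trimethylsilane; 9 (Z)-2-bromobut-2-enal
Product: 12 (E)-2-[4-(trimethylsilyl)but-3-yn-1-yl]but-2-enal, via alkylzinc bromide 11 (not isolated)
Conditions: 10, Zn dust, LiCl, THF, 50 °C; then 9, Pd(PPh3)4 (5 mol%), THF, 23 °C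
Reagents that add atoms: none
Why: Negishi coupling (zinc insertion, then zerovalent palladium catalysis) should replace bromine with retention of alkene geometry and tolerate the aldehyde, giving the enal with the chain cis to the β-methyl group.

**Step 7**
Reactants: 6 rac-tert-butyl[(4,4-dimethyl-3-vinylcyclohex-2-en-1-yl)oxy]dimethylsilane; 12 (E)-2-[4-(trimethylsilyl)but-3-yn-1-yl]but-2-enal
Product: 13 (1S,2R)-8-[(tert-butyldimethylsilyl)oxy]-2,5,5-trimethyl-1-[4-(trimethylsilyl)but-3-yn-1-yl]-1,2,3,5,6,7,8,8a-octahydronaphthalene-1-carbaldehyde (mixture of epimers at the OTBS carbon C1 and the ring-fusion carbon C10)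
Conditions: 6 (2 equiv), (S)-3,3-diphenyl-1-(2-methylphenyl)tetrahydro-1H,3H-pyrrolo[1,2-c][1,3,2]oxazaborole (20 mol%), HNTf2 (18 mol%), CH2Cl2, −78 → −40 °C
Reagents that add atoms: none
Why: Catalytic enantioselective Diels–Alder reaction of the oxazaborolidinium type: the boron-bound s-trans enal adds across the semicyclic diene C10=C5–C6=C7 in a concerted but asynchronous [4π+2π] cycloaddition, with C7–C8 bond formation (free diene terminus to the enal β-carbon) ahead of C9–C10. Ring B closes by this intermolecular suprafacial six-membered cycloaddition, the carbonyl-endo mode being expected because it keeps the α-chain away from the C4 methyl groups. C8 and C9 are fixed relative to each other by the (E)-geometry of the enal (C8 methyl cis to the chain, trans to CHO) and in the absolute sense by the catalyst, which should leave only the C2-Re face of the enal open; C1 and C10 form as mixtures but both become trigonal in step 10, so every diastereomer converges. The step needs regioselectivity (quaternary C9 bonded to C10), which the 1-alkyl-substituted diene terminus and Lewis-acid polarisation should secure, and enal-face selectivity, which rests on the catalyst alone and not on which diene enantiomer or endo/exo mode reacts. The closest known reaction type is the oxazaborolidinium-catalysed Diels–Alder addition of 2-substituted enals to 1-vinylcyclohexene-type dienes.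

**Step 8**
Reactants: 13 Diels–Alder aldehyde
Product: 15 tert-butyldimethyl{[(7R,8R)-4,4,7,8-tetramethyl-8-[4-(trimethylsilyl)but-3-yn-1-yl]-1,2,3,4,6,7,8,8a-octahydronaphthalen-1-yl]oxy}silane (C1/C10 epimers), via tosylhydrazone 14 (not isolated)
Conditions: TsNHNH2, THF, 23 °C; then catecholborane, CHCl3, 0 °C; then NaOAc·3H2O, 60 °C
Reagents that add atoms: none
Why: Kabalka-type tosylhydrazone reduction (hydroboration of C=N, then loss of sulfinate and N2) should turn the neopentyl CHO into the C9 methyl group without touching the silyl groups, the alkyne or the alkene.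

**Step 9**
Reactants: 15 silyl ether
Product: 16 (7R,8R)-8-(but-3-yn-1-yl)-4,4,7,8-tetramethyl-1,2,3,4,6,7,8,8a-octahydronaphthalen-1-ol (C1/C10 epimers)
Conditions: TBAF, THF, 23 °C
Reagents that add atoms: none
Why: fluoride should cleave both the TBS ether and the alkynyl C–Si bond in one operation.

**Step 10**
Reactants: 16 alcohol
Product: 18 (7R,8R)-8-(but-3-yn-1-yl)-4,4,7,8-tetramethyl-3,4,5,6,7,8-hexahydronaphthalen-1(2H)-one, via nonconjugated ketone 17 (not isolated)
Conditions: Dess–Martin periodinane, NaHCO3, CH2Cl2, 23 °C; then DBU (0.2 equiv), CH2Cl2, 23 °C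
Reagents that add atoms: none
Why: Dess–Martin oxidation followed by base-mediated conjugation through the dienolate should funnel all C1/C10 epimers into the single tetrasubstituted C5=C10 enone.

**Step 11**
Reactants: 18 enone
Product: 19 (1R,7R,8R)-8-(but-3-yn-1-yl)-4,4,7,8-tetramethyl-1,2,3,4,5,6,7,8-octahydronaphthalen-1-ol
Conditions: (S)-1-methyl-3,3-diphenyltetrahydro-1H,3H-pyrrolo[1,2-c][1,3,2]oxazaborole (0.5 equiv), catecholborane, toluene, −78 °C
Reagents that add atoms: none
Why: Corey–Bakshi–Shibata reduction with the alkenyl carbon as the large group should give the (1R)-allylic alcohol under reagent control, and catecholborane at low temperature spares the terminal alkyne.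

**Step 12**
Reactants: 19 allylic alcohol
Product: 22 (1R,2R,4aS)-1-(but-3-yn-1-yl)-1,2,5,5-tetramethyl-1,2,3,4,4a,5,6,7-octahydronaphthalene, via sulfonylhydrazine 20 (not isolated), via allylic diazene 21 (not isolated)
Conditions: 2-O2NC6H4SO2NHNH2, PPh3, DEAD, N-methylmorpholine, −30 → 23 °C
Reagents that add atoms: none
Why: Myers reductive 1,3-transposition, in which Mitsunobu displacement with inversion, loss of sulfinic acid and retro-ene loss of N2 from the diazene deliver hydrogen suprafacially to C5 on the face opposite the original OH, setting C5 and placing the alkene at C1=C10.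

**Step 13**
Reactants: 23 methyl (2R)-3-hydroxy-2-methylpropanoate
Product: 24 methyl (2R)-3-[(tert-butyldimethylsilyl)oxy]-2-methylpropanoate
Conditions: TBSCl, imidazole, CH2Cl2, 23 °C
Reagents that add atoms: tert-butyldimethylsilyl chloride CC(C)(C)[Si](C)(C)Cl
Why: standard silylation of the Roche ester, whose stereocentre becomes Cα.

**Step 14**
Reactants: 24 silyl ether ester
Product: 25 (2R)-3-[(tert-butyldimethylsilyl)oxy]-2-methylpropanal
Conditions: i-Bu2AlH, CH2Cl2, −78 °C
Reagents that add atoms: none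
Why: partial ester reduction stops at the aldehyde through the stable tetrahedral aluminium hemiacetal, and cold work-up with immediate use should keep the α-stereocentre.

**Step 15**
Reactants: 25 aldehyde
Product: 26 tert-butyldimethyl[(2R)-2-(oxiran-2-yl)propoxy]silane (both epimers at the oxirane carbon)
Conditions: Me3S+ I−, n-BuLi, THF, −10 → 0 °C
Reagents that add atoms: trimethylsulfonium iodide C[S+](C)C.[I-]
Why: Corey–Chaykovsky methylene transfer gives the terminal epoxide; the new centre is not controlled here and is sorted in step 16.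

**Step 16**
Reactants: 26 epoxide mixture
Product: 27 tert-butyldimethyl{(2R)-2-[(2S)-oxiran-2-yl]propoxy}silane
Conditions: (S,S)-(salen)Co(OAc) (0.5 mol%, trivalent cobalt; salen = N,N'-bis(3,5-di-tert-butylsalicylidene)cyclohexane-1,2-diamine dianion), H2O (0.6 equiv), THF, 0 → 23 °C
Reagents that add atoms: none
Why: Jacobsen hydrolytic kinetic resolution, in which the (S,S)-catalyst should hydrolyse the (2R)-oxirane epimer and leave the (2S)-oxirane, so the carbinol centre that becomes C3' is set by the catalyst.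

**Step 17**
Reactants: 22 alkyne; 27 (S)-epoxide
Product: 30 (2R,3R,5E)-1-[(tert-butyldimethylsilyl)oxy]-8-Dec-2,6-dimethyloct-5-en-3-ol, via alkenylalane 28 (not isolated), via lithium alanate 29 (not isolated)
Conditions: Me3Al, Cp2ZrCl2, CH2Cl2, 0 → 23 °C; then n-BuLi, hexane/THF, −78 °C; then 27, −78 → 0 °C
Reagents that add atoms: trimethylaluminium C[Al](C)C
Why: Negishi zirconium-catalysed carboalumination adds CH3–Al syn with methyl on the internal carbon, fixing the (E)-trisubstituted alkene, and the derived alkenylalanate should open the terminal epoxide at CH2 with retention of both the alkene geometry and the carbinol configuration.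

**Step 18**
Reactants: 30 homoallylic alcohol
Product: 31 (2R,3R)-4-[(tert-butyldimethylsilyl)oxy]-1-[(2S,3S)-3-(2-Dec-ethyl)-3-methyloxiran-2-yl]-3-methylbutan-2-ol
Conditions: VO(acac)2 (5 mol%), t-BuOOH, CH2Cl2, 0 °C
Reagents that add atoms: tert-butyl hydroperoxide CC(C)(C)OO
Why: hydroxyl-directed vanadium-catalysed epoxidation of a homoallylic alcohol through a chair-like vanadate transition state (carbinol substituent equatorial, allylic strain from the cis methyl) should give the 1,3-syn epoxy alcohol and leave the remote C1=C10 alkene alone.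

**Step 19**
Reactants: 31 epoxy alcohol
Product: 32 (2R,3R)-4-[(tert-butyldimethylsilyl)oxy]-1-[(2S,3S)-3-(2-Dec-ethyl)-3-methyloxiran-2-yl]-3-methylbutan-2-yl methanesulfonate
Conditions: MsCl, Et3N, CH2Cl2, −20 °C
Reagents that add atoms: methanesulfonyl chloride CS(=O)(=O)Cl
Why: mesylation with retention activates C3' for the later invertive ring closure.

**Step 20**
Reactants: 32 epoxy mesylate
Product: 34 (3S,5S,6R)-3-{(2R)-1-[(tert-butyldimethylsilyl)oxy]propan-2-yl}-6-(2-Dec-ethyl)-6-methyl-1,2-dioxan-5-ol (ring numbered as in the target), via hydroperoxide 33 (not isolated)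
Conditions: H2O2 (ethereal), H3PMo12O40 (cat.), Et2O, 23 °C; then KOtBu, 18-crown-6, THF, 0 °C
Reagents that add atoms: hydrogen peroxide OO
Why: acid-catalysed perhydrolysis of the trisubstituted epoxide at its tertiary carbon with inversion sets C6', and 6-exo-tet intramolecular alkylation of the hydroperoxide by the mesylate with inversion at C3' should close the 1,2-dioxane through a chair with the side chain, the C12 chain and the hydroxyl equatorial and the methyl axial.

**Step 21**
Reactants: 34 hydroxy dioxane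
Product: 35 (3S,6R)-3-{(2R)-1-[(tert-butyldimethylsilyl)oxy]propan-2-yl}-6-(2-Dec-ethyl)-6-methyl-3,6-dihydro-1,2-dioxine
Conditions: Burgess reagent (MeO2CN−SO2N+Et3), benzene, 50 °C
Reagents that add atoms: none
Why: Burgess syn-dehydration can remove only a C4' hydrogen because C6' is quaternary, so the C4'=C5' alkene should be the sole regioisomer.

**Step 22**
Reactants: 35 dihydrodioxine
Product: 36 tert-butyl{(2R)-2-[(3S,6R)-6-(2-Dec-ethyl)-6-methyl-1,2-dioxan-3-yl]propoxy}dimethylsilane
Conditions: KO2CN=NCO2K, AcOH, CH2Cl2/MeOH, 0 → 23 °C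
Reagents that add atoms: none
Why: diimide reduction saturates the cis-disubstituted ring alkene without cleaving the O–O bond and should not touch the hindered trisubstituted C1=C10 alkene.

**Step 23**
Reactants: 36 silyl ether
Product: 37 (2R)-2-[(3S,6R)-6-(2-Dec-ethyl)-6-methyl-1,2-dioxan-3-yl]propan-1-ol
Conditions: HF·pyridine, THF, 0 °C
Reagents that add atoms: none
Why: acidic fluoride desilylation avoids the base-induced Kornblum–DeLaMare cleavage that the C3'–H peroxide could suffer.

**Step 24**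
Reactants: 37 primary alcohol
Product: 39 mycaperoxide H, (2S)-2-[(3S,6R)-6-(2-Dec-ethyl)-6-methyl-1,2-dioxan-3-yl]propanoic acid, via aldehyde 38 (not isolated)
Conditions: TEMPO (cat.), PhI(OAc)2, MeCN/H2O, 23 °C
Reagents that add atoms: water O
Why: oxoammonium (TEMPO/PhI(OAc)2) oxidation of the primary alcohol through the aldehyde hydrate under near-neutral conditions should give the acid while keeping the peroxide, the alkene and the Cα stereocentre.

**Compound list**

1 | 4,4-dimethylcyclohexane-1,3-dione | CC1(C)CCC(=O)CC1=O | starting material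
2 | 3-ethoxy-6,6-dimethylcyclohex-2-en-1-one | CCOC1=CC(=O)C(C)(C)CC1 | intermediate
3 | 3-ethoxy-6,6-dimethyl-1-vinylcyclohex-2-en-1-ol | CCOC1=CC(O)(C=C)C(C)(C)CC1 | intermediate
4 | 4,4-dimethyl-3-vinylcyclohex-2-en-1-one | C=CC1=CC(=O)CCC1(C)C | intermediate
5 | rac-4,4-dimethyl-3-vinylcyclohex-2-en-1-ol | C=CC1=CC(O)CCC1(C)C | intermediate
6 | rac-tert-butyl[(4,4-dimethyl-3-vinylcyclohex-2-en-1-yl)oxy]dimethylsilane | C=CC1=CC(O[Si](C)(C)C(C)(C)C)CCC1(C)C | intermediate
7 | (E)-but-2-enal | C/C=C/C=O | starting material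
8 | 2,3-dibromobutanal | CC(Br)C(Br)C=O | intermediate
9 | (Z)-2-bromobut-2-enal | C/C=C(\Br)C=O | intermediate
10 | (4-bromobut-1-yn-1-yl)trimethylsilane | C[Si](C)(C)C#CCCBr | starting material
11 | [4-(trimethylsilyl)but-3-yn-1-yl]zinc bromide | C[Si](C)(C)C#CCC[Zn]Br | intermediate
12 | (E)-2-[4-(trimethylsilyl)but-3-yn-1-yl]but-2-enal | C/C=C(/C=O)CCC#C[Si](C)(C)C | intermediate
13 | (1S,2R)-8-[(tert-butyldimethylsilyl)oxy]-2,5,5-trimethyl-1-[4-(trimethylsilyl)but-3-yn-1-yl]-1,2,3,5,6,7,8,8a-octahydronaphthalene-1-carbaldehyde (C8/C8a epimers) | C[Si](C)(C)C#CCC[C@@]1(C=O)C2C(O[Si](C)(C)C(C)(C)C)CCC(C)(C)C2=CC[C@H]1C | intermediate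
14 | 4-methylbenzenesulfonylhydrazone of 13 | C[Si](C)(C)C#CCC[C@@]1(C=NNS(=O)(=O)c3ccc(C)cc3)C2C(O[Si](C)(C)C(C)(C)C)CCC(C)(C)C2=CC[C@H]1C | intermediate
15 | tert-butyldimethyl{[(7R,8R)-4,4,7,8-tetramethyl-8-[4-(trimethylsilyl)but-3-yn-1-yl]-1,2,3,4,6,7,8,8a-octahydronaphthalen-1-yl]oxy}silane (C1/C8a epimers) | C[Si](C)(C)C#CCC[C@@]1(C)C2C(O[Si](C)(C)C(C)(C)C)CCC(C)(C)C2=CC[C@H]1C | intermediate
16 | (7R,8R)-8-(but-3-yn-1-yl)-4,4,7,8-tetramethyl-1,2,3,4,6,7,8,8a-octahydronaphthalen-1-ol (C1/C8a epimers) | C#CCC[C@@]1(C)C2C(O)CCC(C)(C)C2=CC[C@H]1C | intermediate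
17 | (7R,8R)-8-(but-3-yn-1-yl)-4,4,7,8-tetramethyl-3,4,6,7,8,8a-hexahydronaphthalen-1(2H)-one (C8a epimers) | C#CCC[C@@]1(C)C2C(=O)CCC(C)(C)C2=CC[C@H]1C | intermediate
18 | (7R,8R)-8-(but-3-yn-1-yl)-4,4,7,8-tetramethyl-3,4,5,6,7,8-hexahydronaphthalen-1(2H)-one | C#CCC[C@@]1(C)C2=C(CC[C@H]1C)C(C)(C)CCC2=O | intermediate
19 | (1R,7R,8R)-8-(but-3-yn-1-yl)-4,4,7,8-tetramethyl-1,2,3,4,5,6,7,8-octahydronaphthalen-1-ol | C#CCC[C@@]1(C)C2=C(CC[C@H]1C)C(C)(C)CC[C@H]2O | intermediate
20 | 1-[(1S,7R,8R)-8-(but-3-yn-1-yl)-4,4,7,8-tetramethyl-1,2,3,4,5,6,7,8-octahydronaphthalen-1-yl]-1-(2-nitrophenylsulfonyl)hydrazine | C#CCC[C@@]1(C)C2=C(CC[C@H]1C)C(C)(C)CC[C@@H]2N(N)S(=O)(=O)c1ccccc1[N+](=O)[O-] | intermediate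
21 | [(1S,7R,8R)-8-(but-3-yn-1-yl)-4,4,7,8-tetramethyl-1,2,3,4,5,6,7,8-octahydronaphthalen-1-yl]diazene | C#CCC[C@@]1(C)C2=C(CC[C@H]1C)C(C)(C)CC[C@@H]2N=N | intermediate
22 | (1R,2R,4aS)-1-(but-3-yn-1-yl)-1,2,5,5-tetramethyl-1,2,3,4,4a,5,6,7-octahydronaphthalene | C#CCC[C@@]1(C)C2=CCCC(C)(C)[C@@H]2CC[C@H]1C | intermediate
23 | methyl (2R)-3-hydroxy-2-methylpropanoate | C[C@H](CO)C(=O)OC | starting material
24 | methyl (2R)-3-[(tert-butyldimethylsilyl)oxy]-2-methylpropanoate | C[C@H](CO[Si](C)(C)C(C)(C)C)C(=O)OC | intermediate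
25 | (2R)-3-[(tert-butyldimethylsilyl)oxy]-2-methylpropanal | C[C@H](CO[Si](C)(C)C(C)(C)C)C=O | intermediate
26 | tert-butyldimethyl[(2R)-2-(oxiran-2-yl)propoxy]silane (oxirane epimers) | C[C@H](CO[Si](C)(C)C(C)(C)C)C1CO1 | intermediate
27 | tert-butyldimethyl{(2R)-2-[(2S)-oxiran-2-yl]propoxy}silane | C[C@H](CO[Si](C)(C)C(C)(C)C)[C@H]1CO1 | intermediate
28 | [(1E)-4-Dec-2-methylbut-1-en-1-yl]dimethylalane | C[Al](C)/C=C(\C)CC[C@@]1(C)C2=CCCC(C)(C)[C@@H]2CC[C@H]1C | intermediate
29 | lithium butyl[(1E)-4-Dec-2-methylbut-1-en-1-yl]dimethylaluminate | [Li+].CCCC[Al-](C)(C)/C=C(\C)CC[C@@]1(C)C2=CCCC(C)(C)[C@@H]2CC[C@H]1C | intermediate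
30 | (2R,3R,5E)-1-[(tert-butyldimethylsilyl)oxy]-8-Dec-2,6-dimethyloct-5-en-3-ol | C[C@H](CO[Si](C)(C)C(C)(C)C)[C@H](O)C/C=C(\C)CC[C@@]1(C)C2=CCCC(C)(C)[C@@H]2CC[C@H]1C | intermediate
31 | (2R,3R)-4-[(tert-butyldimethylsilyl)oxy]-1-[(2S,3S)-3-(2-Dec-ethyl)-3-methyloxiran-2-yl]-3-methylbutan-2-ol | C[C@H](CO[Si](C)(C)C(C)(C)C)[C@H](O)C[C@@H]1O[C@@]1(C)CC[C@@]2(C)C3=CCCC(C)(C)[C@@H]3CC[C@H]2C | intermediate
32 | methanesulfonate of 31 | C[C@H](CO[Si](C)(C)C(C)(C)C)[C@H](OS(C)(=O)=O)C[C@@H]1O[C@@]1(C)CC[C@@]2(C)C3=CCCC(C)(C)[C@@H]3CC[C@H]2C | intermediate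
33 | (2R,3R,5S,6R)-1-[(tert-butyldimethylsilyl)oxy]-8-Dec-6-hydroperoxy-5-hydroxy-2,6-dimethyloctan-3-yl methanesulfonate | C[C@H](CO[Si](C)(C)C(C)(C)C)[C@H](OS(C)(=O)=O)C[C@H](O)[C@](C)(OO)CC[C@@]1(C)C2=CCCC(C)(C)[C@@H]2CC[C@H]1C | intermediate
34 | (3S,5S,6R)-3-{(2R)-1-[(tert-butyldimethylsilyl)oxy]propan-2-yl}-6-(2-Dec-ethyl)-6-methyl-1,2-dioxan-5-ol | C[C@H](CO[Si](C)(C)C(C)(C)C)[C@@H]1C[C@H](O)[C@@](C)(CC[C@@]2(C)C3=CCCC(C)(C)[C@@H]3CC[C@H]2C)OO1 | intermediate
35 | (3S,6R)-3-{(2R)-1-[(tert-butyldimethylsilyl)oxy]propan-2-yl}-6-(2-Dec-ethyl)-6-methyl-3,6-dihydro-1,2-dioxine | C[C@H](CO[Si](C)(C)C(C)(C)C)[C@@H]1C=C[C@@](C)(CC[C@@]2(C)C3=CCCC(C)(C)[C@@H]3CC[C@H]2C)OO1 | intermediate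
36 | tert-butyl{(2R)-2-[(3S,6R)-6-(2-Dec-ethyl)-6-methyl-1,2-dioxan-3-yl]propoxy}dimethylsilane | C[C@H](CO[Si](C)(C)C(C)(C)C)[C@@H]1CC[C@@](C)(CC[C@@]2(C)C3=CCCC(C)(C)[C@@H]3CC[C@H]2C)OO1 | intermediate
37 | (2R)-2-[(3S,6R)-6-(2-Dec-ethyl)-6-methyl-1,2-dioxan-3-yl]propan-1-ol | C[C@H](CO)[C@@H]1CC[C@@](C)(CC[C@@]2(C)C3=CCCC(C)(C)[C@@H]3CC[C@H]2C)OO1 | intermediate
38 | (2S)-2-[(3S,6R)-6-(2-Dec-ethyl)-6-methyl-1,2-dioxan-3-yl]propanal | C[C@H](C=O)[C@@H]1CC[C@@](C)(CC[C@@]2(C)C3=CCCC(C)(C)[C@@H]3CC[C@H]2C)OO1 | intermediate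
39 | mycaperoxide H, (2S)-2-[(3S,6R)-6-(2-Dec-ethyl)-6-methyl-1,2-dioxan-3-yl]propanoic acid | C[C@H](C(=O)O)[C@@H]1CC[C@@](C)(CC[C@@]2(C)C3=CCCC(C)(C)[C@@H]3CC[C@H]2C)OO1 | target

**Step count and risks**

Total step count: 24. Longest linear sequence: 18 steps (steps 1–4, 7–12, 17–24).

Steps most likely to fail:

1. Step 7 (key cycloaddition). Risk: low reactivity of the trisubstituted enal toward the hindered diene terminus, ionisation of the allylic silyl ether by the acid catalyst, or insufficient enal-face selectivity. Fallback, from 4 and 12, returning at 16: the union would be made intramolecular and substrate-controlled. Dienone 4 is reduced with the (S)-methyl oxazaborolidine and catecholborane to (R)-4,4-dimethyl-3-vinylcyclohex-2-en-1-ol F1. Enal 12 is oxidised (NaClO2, NaH2PO4, 2-methylbut-2-ene) to (E)-2-[4-(trimethylsilyl)but-3-yn-1-yl]but-2-enoic acid F2. The two are esterified (DCC, DMAP) to the dienyl ester F3. A thermal ester-tethered intramolecular Diels–Alder reaction (toluene, BHT, 190 °C) through the carbonyl-endo mode, with the tether fixing the diene face, should give the cis-fused tricyclic lactone F4 with the same C8/C9 configuration. i-Bu2AlH gives the lactol F5; tosylhydrazone formation and catecholborane/NaOAc·3H2O reduction of its open hydroxy aldehyde form give the C9-methyl alcohol F6; TBAF as in step 9 then gives a single diastereomer of 16. A competing carbonyl-exo cycloaddition would erode the enantiomeric purity on this path.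

2. Step 20 (perhydrolysis and ring closure). Risk: acid-promoted rearrangement of the epoxide, attack of the peroxomolybdate on the C1=C10 alkene, or base-induced peroxide cleavage during cyclisation. Fallback, from 30, returning at 36: the C6'–O bond would be made by a radical route. Alcohol 30 is mesylated to (2R,3R,5E)-1-[(tert-butyldimethylsilyl)oxy]-8-Dec-2,6-dimethyloct-5-en-3-yl methanesulfonate F8. Mukaiyama–Isayama hydroperoxysilylation (Co(acac)2, O2, Et3SiH) of the side-chain alkene gives the tertiary triethylsilyl peroxide F9 as both C6' epimers. K2CO3 in MeOH unmasks the hydroperoxide, which closes onto the mesylate with inversion to give 36 and its C6' epimer, to be separated. This path bypasses steps 18, 21 and 22 but gives no control at C6'.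

3. Step 12 (reductive transposition). Risk: failure of the Mitsunobu displacement at the hindered C1 carbinol (elimination or no reaction). Fallback, from 18, returning at 22: enone 18 is condensed with TsNHNH2 to the α,β-unsaturated tosylhydrazone F7 and reduced with catecholborane, then NaOAc·3H2O (alkene-migrating tosylhydrazone reduction). This reaches 22 through the same type of allylic diazene, with C5 then resting on the facial preference of hydride addition at C1 and not on the CBS-set carbinol.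

**Further compounds**

F1 | step 7 | (R)-4,4-dimethyl-3-vinylcyclohex-2-en-1-ol | C=CC1=C[C@H](O)CCC1(C)C
F2 | step 7 | (E)-2-[4-(trimethylsilyl)but-3-yn-1-yl]but-2-enoic acid | C/C=C(/C(=O)O)CCC#C[Si](C)(C)C
F3 | step 7 | (1R)-4,4-dimethyl-3-vinylcyclohex-2-en-1-yl (E)-2-[4-(trimethylsilyl)but-3-yn-1-yl]but-2-enoate | C/C=C(/C(=O)O[C@H]1C=C(C=C)C(C)(C)CC1)CCC#C[Si](C)(C)C
F4 | step 7 | cis-fused tricyclic lactone (C1–O–C(=O)–C9 bridge, C5=C6 alkene) | C[Si](C)(C)C#CCC[C@@]1(C(=O)O[C@@H]2CCC(C)(C)C3=CC[C@H]1C)[C@H]23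
F5 | step 7 | lactol of F4 | C[Si](C)(C)C#CCC[C@@]1(C(O)O[C@@H]2CCC(C)(C)C3=CC[C@H]1C)[C@H]23
F6 | step 7 | (1R,7R,8R,8aS)-4,4,7,8-tetramethyl-8-[4-(trimethylsilyl)but-3-yn-1-yl]-1,2,3,4,6,7,8,8a-octahydronaphthalen-1-ol | C[Si](C)(C)C#CCC[C@@]1(C)[C@@H]2[C@H](O)CCC(C)(C)C2=CC[C@H]1C
F7 | step 12 | 4-methylbenzenesulfonylhydrazone of 18 | C#CCC[C@@]1(C)C2=C(CC[C@H]1C)C(C)(C)CCC2=NNS(=O)(=O)c1ccc(C)cc1
F8 | step 20 | (2R,3R,5E)-1-[(tert-butyldimethylsilyl)oxy]-8-Dec-2,6-dimethyloct-5-en-3-yl methanesulfonate | C[C@H](CO[Si](C)(C)C(C)(C)C)[C@H](OS(C)(=O)=O)C/C=C(\C)CC[C@@]1(C)C2=CCCC(C)(C)[C@@H]2CC[C@H]1C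
F9 | step 20 | (2R,3R)-1-[(tert-butyldimethylsilyl)oxy]-8-Dec-2,6-dimethyl-6-[(triethylsilyl)peroxy]octan-3-yl methanesulfonate (C6 epimers) | C[C@H](CO[Si](C)(C)C(C)(C)C)[C@H](OS(C)(=O)=O)CCC(C)(OO[Si](CC)(CC)CC)CC[C@@]1(C)C2=CCCC(C)(C)[C@@H]2CC[C@H]1C
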